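## Analysis of the target

The target 24 is a chamigrene-type spiro[5.5]undecane, numbered here and throughout so that ring B is C1–C6 (C1 acetoxy carbon, C3 the methyl- and chlorine-bearing carbon, C4 the bromine-bearing carbon, C6 the spiro carbon) and ring A is C6–C11 (C7 the gem-dimethyl carbon, C8=C9, C10 the carbonyl, C11 the methylidene-bearing carbon). There are four stereocentres, (1S,3R,4R,6R). The C1 acetate and the C3 chlorine are cis (1,3), the C4 bromine is trans to the chlorine, and the acetate lies on the face of ring B that carries C11 while the bromine lies on the face that carries C7. In the relaxed chair the three heteroatom substituents and C7 are equatorial, but a chair-like diaxial addition that gives this isomer must place the bromine syn-axial to C7, so the halogenation needs help. The sensitive groups are the cross-conjugated α-methylidene enone (Michael acceptor, adds amines), the vicinal tertiary chloride and secondary bromide (loss of HX with base) and the acetate. The main difficulty is C6, a quaternary stereocentre flanked by the quaternary C7 and by C11, whose absolute configuration must be set first and then relayed to C1 and from C1 to C3 and C4. The strategy rests on one feature: C6 is the β-carbon of a cyclohexenone (C10 carbonyl, C11 α-carbon, C7 γ-carbon) and has to gain the C5 methylene. A [2+2] photocycloaddition with allene puts that CH2 on the β-carbon and a second carbon (the future C4) on C11, from which it is later cut loose.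

## Retrosynthetic reasoning

**Exocyclic methylidene.** The C11=CH2 bond of 24 is cut first, back to enone 20 by way of the Mannich base 22 (with 21 and 23 as transient species). The α-methylidene enone is the most reactive group and should exist only at the end. In 20, C11 is the only enolisable position (C9 is vinylic, C7 is quaternary), so a one-carbon iminium electrophile has no choice of site. The forward reaction must avoid strong base because halides and acetate are present.

**Ring A unsaturation.** The C8=C9 double bond of 20 is removed to give ketone 19. Only the C9 side of the carbonyl has a β-hydrogen, since C11 is bonded to C6, so dehydrogenation is regiochemically unambiguous.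

**Heteroatoms of ring B.** The acetate of 19 goes back to alcohol 18, and the C3–Cl and C4–Br bonds are cut together to give cyclohexenol 17. Anti addition to the trisubstituted alkene puts chlorine on the tertiary carbon and makes the trans relationship automatic. Only the face has to be controlled, and the one handle is the C1 hydroxyl, which is cis to chlorine in the target. The hydroxyl is therefore kept free until after the addition and used to deliver the chloride.

**Ring B.** The C3=C4 bond of 17 is opened by retro-metathesis to diene 16. C6 then carries an allyl arm (C5, C4) and a 1-hydroxy-3-methylbut-3-enyl arm (C1, C2, C3). Both arms end in terminal alkenes that are easy to install, and closure gives the six-membered ring with the alkene exactly where the halogens must go.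

**C1–C2 bond.** Cutting between the carbinol carbon and C2 gives aldehyde 14 and the methallyl nucleophile from 15. The aldehyde sits on a quaternary carbon and cannot epimerise. The two CH2 arms on C6 are of similar size, so substrate control would be unreliable and a chiral borane sets C1.

**Functional group changes 14 ⇐ 13 ⇐ 12 ⇐ 11 ⇐ 10.** The allyl arm comes from a CH2CO2Me arm by partial reduction and one-carbon olefination, which needs the C10 ketone masked (11 to 13). The formyl carbon has been carried as a dioxolane since the photochemical step. In 10 the carbons that become C1 and C4 are at different oxidation states and cannot be confused.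

**Unravelling the cyclobutane, 10 ⇐ 9 ⇐ 8.** In the forward sense the bond between C11 and the future C4 is broken by a retro-Claisen cleavage. Backwards, this bond is reconnected to give the cyclobutane-1,3-dione 9, and exchange of one carbonyl oxygen for a methylidene gives photoadduct 8. Ring strain drives the cleavage, and it leaves on C6 a two-carbon arm that no polar conjugate addition could deliver to so crowded a β-carbon.

**Key disconnection, 8 ⇐ 6 + 7.** The C6–C5 and C11–C4 bonds of the cyclobutane are cut. C6 is the β-carbon of enone 6, and a triplet-state cycloaddition is far less sensitive to the neighbouring CMe2 than cuprate or enolate chemistry. One step gives the quaternary stereocentre, its C5 methylene and a latent two-carbon arm from an achiral enone. The absolute configuration comes from a chiral Lewis acid on the carbonyl.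

**Precursor, 6 ⇐ 5 ⇐ 2 + 3, 2 ⇐ 1.** The bond between the ring and the masked formyl carbon is made by a carbonyl-transposing 1,2-addition of metallated 3 to vinylogous ester 2, and 2 comes from dione 1.

## Alternatives that were turned down

**Alternative 1:** Claisen ring contraction. The C6–C7 bond is cut. Forward, heating (2R)-7-methyl-2-(2-methylprop-1-en-1-yl)-3,4,5,8-tetrahydro-2H-chromene A2 should trigger a [3,3] shift of the ring-fusion enol ether and the alkenyl group. This forms the C6–C7 bond, breaks the C–O bond, closes ring A and frees the C1 ketone, giving (6R)-3,7,7-trimethylspiro[5.5]undeca-3,8-dien-1-one A1.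
- For: the most congested bond is formed intramolecularly with transfer of chirality from an easily set carbinol centre. Both ring alkenes arrive in useful positions (C3=C4 for halogenation, C8=C9 for allylic oxidation to the enone), and no protecting groups are needed.
- Against: A2 is an acid-labile 1,4-diene enol ether that isomerises or aromatises easily. Its allylic C–O bond would not survive a dissolving-metal reduction, so the alkenyl group must be attached afterwards. The shift joins a fully substituted enol ether carbon to a disubstituted allyl terminus through a bridged transition state, so ionisation of the allylic C–O bond can compete. After A1, the C10 oxygen must be introduced by allylic oxidation in the presence of the ring B alkene, whose allylic CH2 groups are equally reactive, and the C1 ketone must be reduced face-selectively.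
- Comparison: this route is stronger on step economy and on the C6–C7 bond. The chosen strategy instead carries the C10 oxygen from the first compound and keeps C1 and C4 chemically distinct, so no late oxidation has to tell two rings apart.

**Alternative 2:** Hydrogen-atom-transfer radical cyclisation. The C7–C8 bond is cut. Forward, Fe(acac)3 with PhSiH3 transfers a hydrogen atom to the isopropenyl group of (1S,2R,4R,5R)-4-bromo-5-chloro-5-methyl-2-(2-oxobut-3-en-1-yl)-2-(prop-1-en-2-yl)cyclohexyl acetate A4. The tertiary radical adds 6-endo to the terminal carbon of the vinyl ketone and gives (1S,3R,4R,6R)-4-bromo-3-chloro-3,7,7-trimethyl-10-oxospiro[5.5]undecan-1-yl acetate A3, which is the same compound as 19.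
- For: radical bond formation at a quaternary carbon tolerates crowding, the conditions are neutral, and the end-game from A3 is the one used here.
- Against: A4 already contains the C6 quaternary stereocentre with four different carbon arms and all three other stereocentres, so the hard problems are moved into the precursor and not solved. The vinyl ketone polymerises easily, and the metal hydride may reduce it or touch the alkyl bromide.
- Comparison: as a ring A closure it is probably more reliable than any single late step of the chosen route. It offers no origin for the spiro stereocentre, which the chosen strategy makes catalytically from an achiral enone.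

**Alternative 3:** Carbenoid cyclopropanation and donor–acceptor opening. The C6–C11 bond is cut. Forward, a chiral bisoxazoline complex of CuOTf converts the achiral 1-diazo-5-(2-methoxy-4-methylcyclohexa-1,4-dien-1-yl)-5-methylhexan-2-one A6 into a carbenoid that adds to the tetrasubstituted enol ether. This closes ring A and a cyclopropane and gives (1S,6S,7S)-6-methoxy-4,11,11-trimethyltricyclo[5.4.0.0^1,6]undec-3-en-8-one A5. Acid would then open the cyclopropane to the C1 ketone and the C11 methylene.
- For: very short. Ring A, the spiro centre and both oxygenated carbons (C1, C10) come in one step, and the C3=C4 alkene is already present.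
- Against: face selection on a tetrasubstituted alkene by a keto-carbenoid is usually modest. Allylic C–H insertion and diene isomerisation or aromatisation compete. After opening, two ketones must be told apart, and C1 must then be reduced selectively and stereoselectively.
- Comparison: this route is clearly stronger in step count. The chosen strategy is longer, but it keeps C1 and C10 distinct from the start (acetal against ketone) and sets C1 by reagent control.

Key step: step 4

Assumption: the sense of induction of the AlBr3-activated oxazaborolidine with enone 6 is taken to follow that known for 3-substituted cyclohex-2-enones; the catalyst antipode that sends 7 to the Re face at C3 of 6 is used, both antipodes being accessible.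

## Route

Step 1
Reactants: 1 4,4-dimethylcyclohexane-1,3-dione
Product: 2 6,6-dimethyl-3-(2-methylpropoxy)cyclohex-2-en-1-one
Conditions: i-BuOH, TsOH·H2O (cat.), PhH, reflux, Dean–Stark
Reagents that add atoms: 2-methylpropan-1-ol, CC(C)CO
Why: Acid-catalysed vinylogous ester formation with azeotropic removal of water; the alcohol should condense at the carbonyl remote from the gem-dimethyl group, so the remaining carbonyl is the one next to CMe2, as step 2 requires; any minor regioisomer is removed by chromatography.

Step 2
Reactants: 2 6,6-dimethyl-3-(2-methylpropoxy)cyclohex-2-en-1-one; 3 1,3-dithiane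
Product: 5 3-(1,3-dithian-2-yl)-4,4-dimethylcyclohex-2-en-1-one, via carbinol adduct 4 (not isolated)
Conditions: 3, n-BuLi, THF, −30 °C; then 2, −78 to 0 °C; then 2 M HCl, THF, rt
Reagents that add atoms: water, O
Why: Stork–Danheiser sequence: 1,2-addition of 2-lithio-1,3-dithiane to the vinylogous ester carbonyl (no α′-hydrogen, so enolisation on that side cannot compete), then acid hydrolysis of the enol ether and loss of water transpose the carbonyl and place the masked formyl carbon next to CMe2; the dithioacetal is stable to dilute acid.

Step 3
Reactants: 5 3-(1,3-dithian-2-yl)-4,4-dimethylcyclohex-2-en-1-one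
Product: 6 3-(1,3-dioxolan-2-yl)-4,4-dimethylcyclohex-2-en-1-one
Conditions: PhI(OCOCF3)2, HOCH2CH2OH, MeCN, 0 °C to rt
Reagents that add atoms: ethane-1,2-diol, OCCO
Why: Oxidative dethioacetalisation with a hypervalent iodine reagent in the presence of the diol turns the dithiane directly into the dioxolane; the enone is inert, and sulfur, which would quench the excited enone and be oxidised by ozone, is removed.

Step 4
Reactants: 6 3-(1,3-dioxolan-2-yl)-4,4-dimethylcyclohex-2-en-1-one; 7 propa-1,2-diene
Product: 8 (1S,6S)-6-(1,3-dioxolan-2-yl)-5,5-dimethyl-8-methylidenebicyclo[4.2.0]octan-2-one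
Conditions: 7 (10 equiv), chiral B-aryl oxazaborolidine activated with AlBr3 (50 mol%), CH2Cl2, −75 °C, hν (366 nm)
Reagents that add atoms: none
Why: Binding of the Lewis acid to the enone carbonyl shifts its absorption to longer wavelength, so that at 366 nm mainly the complex is excited; after intersystem crossing the triplet enone adds to 7 stepwise through a triplet 1,4-diradical, which closes after spin inversion. The closest known reaction is the head-to-head enone–allene [2+2] photocycloaddition that gives β,γ-unsaturated ketones, together with its enantioselective Lewis-acid-catalysed form for 3-substituted cyclohex-2-enones and simple alkenes. The four-membered ring is closed by radical recombination within the diradical and is cis-fused; the new skeletal bonds join C3 of 6 to a terminal carbon of 7 and C2 of 6 to the central carbon of 7. C6 of 8, the future spiro carbon, is set by the catalyst, which shields one face of the bound enone so that 7 approaches the Re face at C3. C1 is set relative to C6 by the strain of the four-six fusion, which leaves only the cis adduct, and C1 loses its stereogenicity in step 5. Head-to-head regioselectivity is needed; it is the normal outcome for allene with cyclic enones and is reinforced here because the small terminal CH2, not the central carbon, bonds to the β-carbon crowded by CMe2 and the dioxolane. Cross-addition should be secured by the excess of 7, and the acetal should survive because an oxocarbenium ion on a carbon attached to the electron-poor β-position is disfavoured.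

Step 5
Reactants: 8 (1S,6S)-6-(1,3-dioxolan-2-yl)-5,5-dimethyl-8-methylidenebicyclo[4.2.0]octan-2-one
Product: 10 methyl 2-[(1R)-1-(1,3-dioxolan-2-yl)-2,2-dimethyl-5-oxocyclohexyl]acetate, via cyclobutane-1,3-dione 9 (not isolated)
Conditions: O3, CH2Cl2/MeOH, Sudan III, −78 °C; Me2S, −78 °C to rt; then NaOMe (0.2 equiv), MeOH, 0 °C to rt
Reagents that add atoms: ozone, [O-][O+]=O; methanol, CO
Why: Ozonolysis cleaves only the exocyclic alkene (end point by indicator, so that the acetal C–H is not attacked) and gives the 2-acylcyclobutanone 9; methoxide adds to the strained cyclobutanone carbonyl and the adduct fragments in a retro-Claisen reaction with the ketone enolate as leaving group, which leaves the CH2CO2Me arm on the quaternary carbon without touching its configuration.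

Step 6
Reactants: 10 methyl 2-[(1R)-1-(1,3-dioxolan-2-yl)-2,2-dimethyl-5-oxocyclohexyl]acetate
Product: 11 methyl 2-[(7R)-7-(1,3-dioxolan-2-yl)-8,8-dimethyl-1,4-dioxaspiro[4.5]decan-7-yl]acetate
Conditions: HOCH2CH2OH, PPTS (cat.), PhH, reflux, Dean–Stark
Reagents that add atoms: ethane-1,2-diol, OCCO
Why: Acid-catalysed ketalisation with removal of water masks the ring ketone so that hydride and ylide in steps 7 and 8 meet only the ester arm; the existing dioxolane is stable under acetal-forming conditions.

Step 7
Reactants: 11 methyl 2-[(7R)-7-(1,3-dioxolan-2-yl)-8,8-dimethyl-1,4-dioxaspiro[4.5]decan-7-yl]acetate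
Product: 12 2-[(7S)-7-(1,3-dioxolan-2-yl)-8,8-dimethyl-1,4-dioxaspiro[4.5]decan-7-yl]acetaldehyde
Conditions: i-Bu2AlH (1.1 equiv), CH2Cl2, −78 °C; MeOH, then aq. potassium sodium tartrate
Reagents that add atoms: none
Why: Partial reduction of the methyl ester; the aluminium hemiacetal is stable at −78 °C and releases the aldehyde only on work-up (the change of descriptor is a priority change, not an inversion).

Step 8
Reactants: 12 2-[(7S)-7-(1,3-dioxolan-2-yl)-8,8-dimethyl-1,4-dioxaspiro[4.5]decan-7-yl]acetaldehyde
Product: 13 (7S)-7-(1,3-dioxolan-2-yl)-8,8-dimethyl-7-(prop-2-en-1-yl)-1,4-dioxaspiro[4.5]decane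
Conditions: Ph3PCH3Br, KOt-Bu, THF, 0 °C to rt
Reagents that add atoms: methyltriphenylphosphonium bromide, C[P+](c1ccccc1)(c1ccccc1)c1ccccc1.[Br-]
Why: Wittig methylenation of the unhindered aldehyde with the non-stabilised ylide turns the two-carbon arm into the allyl group; both acetals are inert to base.

Step 9
Reactants: 13 (7S)-7-(1,3-dioxolan-2-yl)-8,8-dimethyl-7-(prop-2-en-1-yl)-1,4-dioxaspiro[4.5]decane
Product: 14 (1S)-2,2-dimethyl-5-oxo-1-(prop-2-en-1-yl)cyclohexane-1-carbaldehyde
Conditions: 2 M HCl, THF, 45 °C
Reagents that add atoms: water, O
Why: Acid hydrolysis removes both acetals; the aldehyde is bound to a quaternary carbon and cannot enolise, so the stereocentre is safe, and the monosubstituted alkene does not react with dilute aqueous acid.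

Step 10
Reactants: 14 (1S)-2,2-dimethyl-5-oxo-1-(prop-2-en-1-yl)cyclohexane-1-carbaldehyde; 15 2-methylprop-2-en-1-ylmagnesium chloride
Product: 16 (3S)-3-[(1S)-1-hydroxy-3-methylbut-3-en-1-yl]-4,4-dimethyl-3-(prop-2-en-1-yl)cyclohexan-1-one
Conditions: (−)-Ipc2BOMe, 15, Et2O, −78 °C to rt; then 14, −78 °C; then 3 M NaOH, 30% H2O2, 0 °C to rt
Reagents that add atoms: none
Why: Brown asymmetric methallylboration through a closed chair (Zimmerman–Traxler) transition state: the isopinocampheyl groups derived from (+)-α-pinene send the methallyl group to the Si face of the aldehyde and so set C1 as (S); the aldehyde should react much faster than the ring ketone at −78 °C, and reagent control should override the small bias of the quaternary centre, whose two CH2 arms are of similar size.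

Step 11
Reactants: 16 (3S)-3-[(1S)-1-hydroxy-3-methylbut-3-en-1-yl]-4,4-dimethyl-3-(prop-2-en-1-yl)cyclohexan-1-one
Product: 17 (1S,6S)-1-hydroxy-3,7,7-trimethylspiro[5.5]undec-3-en-10-one
Conditions: second-generation Grubbs catalyst [RuCl2(=CHPh)(H2IMes)(PCy3)] (5 mol%), CH2Cl2, 40 °C
Reagents that add atoms: none
Why: Ring-closing olefin metathesis between the monosubstituted and the 1,1-disubstituted alkene closes ring B with the trisubstituted C3=C4 double bond and loss of ethene; the hydroxyl and the ketone are tolerated and the geminal substitution at C6 favours closure.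

Step 12
Reactants: 17 (1S,6S)-1-hydroxy-3,7,7-trimethylspiro[5.5]undec-3-en-10-one
Product: 18 (1S,3R,4R,6R)-4-bromo-3-chloro-1-hydroxy-3,7,7-trimethylspiro[5.5]undecan-10-one
Conditions: ClTi(Oi-Pr)3 (1.2 equiv), CH2Cl2/hexane, 0 °C; then NBS (1.1 equiv), −20 °C
Reagents that add atoms: N-bromosuccinimide, O=C1CCC(=O)N1Br; chlorotitanium triisopropoxide, CC(C)O[Ti](Cl)(OC(C)C)OC(C)C
Why: Proposed new method: ClTi(Oi-Pr)3 exchanges an isopropoxide for the C1 alkoxide, bromonium formation from NBS is reversible on both faces, and only the bromonium ion anti to the alkoxide can be opened intramolecularly by titanium-bound chloride at the tertiary carbon C3 (Markovnikov, six-membered Ti–O–C1–C2–C3···Cl array), which should give Cl cis and Br trans to the C1 oxygen, that is (3R,4R); the closest known reaction is the titanium-alkoxide-directed bromochlorination of allylic alcohols with NBS and ClTi(Oi-Pr)3, where chloride also goes to the carbon 1,3 to the carbinol carbon, and the extension to a cyclic homoallylic alcohol is the untested part.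

Step 13
Reactants: 18 (1S,3R,4R,6R)-4-bromo-3-chloro-1-hydroxy-3,7,7-trimethylspiro[5.5]undecan-10-one
Product: 19 (1S,3R,4R,6R)-4-bromo-3-chloro-3,7,7-trimethyl-10-oxospiro[5.5]undecan-1-yl acetate
Conditions: Ac2O, DMAP (cat.), pyridine, CH2Cl2, rt
Reagents that add atoms: acetic anhydride, CC(=O)OC(C)=O
Why: DMAP-catalysed acylation of the hindered secondary alcohol; the conditions are too weakly basic to eliminate HBr or HCl.

Step 14
Reactants: 19 (1S,3R,4R,6R)-4-bromo-3-chloro-3,7,7-trimethyl-10-oxospiro[5.5]undecan-1-yl acetate
Product: 20 (1S,3R,4R,6R)-4-bromo-3-chloro-3,7,7-trimethyl-10-oxospiro[5.5]undec-8-en-1-yl acetate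
Conditions: IBX, 4-methoxypyridine N-oxide, DMSO, rt
Reagents that add atoms: none
Why: IBX dehydrogenation of the ketone through its enol, run at room temperature with the N-oxide ligand; only the C9 side has a β-hydrogen, so the C8=C9 enone is the only possible product and over-oxidation is excluded; halides and acetate are inert.

Step 15
Reactants: 20 (1S,3R,4R,6R)-4-bromo-3-chloro-3,7,7-trimethyl-10-oxospiro[5.5]undec-8-en-1-yl acetate
Product: 22 (1S,3R,4R,6S)-4-bromo-3-chloro-11-[(dimethylamino)methyl]-3,7,7-trimethyl-10-oxospiro[5.5]undec-8-en-1-yl acetate (both C11 epimers), via silyl dienol ether 21 (not isolated)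
Conditions: TMSOTf, Et3N, CH2Cl2, 0 °C; then CH2=NMe2+ I−, CH2Cl2, rt; aq. NaHCO3
Reagents that add atoms: N,N-dimethylmethaniminium iodide (Eschenmoser's salt), C=[N+](C)C.[I-]
Why: Soft enolisation can occur only toward C11 (C9 is vinylic, C7 quaternary) and gives the 2-silyloxy diene 21, which undergoes a Mannich reaction with the small iminium ion at C11 without any strong base that could attack the acetate or the halides; the new C11 centre is of no consequence.

Step 16
Reactants: 22 (1S,3R,4R,6S)-4-bromo-3-chloro-11-[(dimethylamino)methyl]-3,7,7-trimethyl-10-oxospiro[5.5]undec-8-en-1-yl acetate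
Product: 24 (1S,3R,4R,6R)-4-bromo-3-chloro-3,7,7-trimethyl-11-methylidene-10-oxospiro[5.5]undec-8-en-1-yl acetate, via ammonium iodide 23 (not isolated)
Conditions: MeI, CH2Cl2/Et2O, rt; then aq. NaHCO3, CH2Cl2, rt
Reagents that add atoms: none
Why: Methylation of the amine followed by E1cB (Hofmann-type) elimination of trimethylamine from the β-ammonio ketone with mild base installs the exocyclic methylidene; bicarbonate should not touch the vicinal halides or the acetate.

## Compound list

1 | 4,4-dimethylcyclohexane-1,3-dione | O=C1CCC(C)(C)C(=O)C1 | starting material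
2 | 6,6-dimethyl-3-(2-methylpropoxy)cyclohex-2-en-1-one | CC(C)COC1=CC(=O)C(C)(C)CC1 | intermediate
3 | 1,3-dithiane | C1CSCSC1 | starting material
4 | 1-(1,3-dithian-2-yl)-6,6-dimethyl-3-(2-methylpropoxy)cyclohex-2-en-1-ol (racemic, not isolated) | CC(C)COC1=CC(O)(C2SCCCS2)C(C)(C)CC1 | intermediate
5 | 3-(1,3-dithian-2-yl)-4,4-dimethylcyclohex-2-en-1-one | O=C1C=C(C2SCCCS2)C(C)(C)CC1 | intermediate
6 | 3-(1,3-dioxolan-2-yl)-4,4-dimethylcyclohex-2-en-1-one | O=C1C=C(C2OCCO2)C(C)(C)CC1 | intermediate
7 | propa-1,2-diene | C=C=C | starting material
8 | (1S,6S)-6-(1,3-dioxolan-2-yl)-5,5-dimethyl-8-methylidenebicyclo[4.2.0]octan-2-one | C=C1C[C@]2(C3OCCO3)[C@H]1C(=O)CCC2(C)C | intermediate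
9 | (1S,6S)-6-(1,3-dioxolan-2-yl)-5,5-dimethylbicyclo[4.2.0]octane-2,8-dione (not isolated) | O=C1C[C@]2(C3OCCO3)[C@H]1C(=O)CCC2(C)C | intermediate
10 | methyl 2-[(1R)-1-(1,3-dioxolan-2-yl)-2,2-dimethyl-5-oxocyclohexyl]acetate | COC(=O)C[C@]1(C2OCCO2)CC(=O)CCC1(C)C | intermediate
11 | methyl 2-[(7R)-7-(1,3-dioxolan-2-yl)-8,8-dimethyl-1,4-dioxaspiro[4.5]decan-7-yl]acetate | COC(=O)C[C@]1(C2OCCO2)CC2(OCCO2)CCC1(C)C | intermediate
12 | 2-[(7S)-7-(1,3-dioxolan-2-yl)-8,8-dimethyl-1,4-dioxaspiro[4.5]decan-7-yl]acetaldehyde | O=CC[C@]1(C2OCCO2)CC2(OCCO2)CCC1(C)C | intermediate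
13 | (7S)-7-(1,3-dioxolan-2-yl)-8,8-dimethyl-7-(prop-2-en-1-yl)-1,4-dioxaspiro[4.5]decane | C=CC[C@]1(C2OCCO2)CC2(OCCO2)CCC1(C)C | intermediate
14 | (1S)-2,2-dimethyl-5-oxo-1-(prop-2-en-1-yl)cyclohexane-1-carbaldehyde | C=CC[C@]1(C=O)CC(=O)CCC1(C)C | intermediate
15 | 2-methylprop-2-en-1-ylmagnesium chloride | CC(=C)C[Mg]Cl | starting material
16 | (3S)-3-[(1S)-1-hydroxy-3-methylbut-3-en-1-yl]-4,4-dimethyl-3-(prop-2-en-1-yl)cyclohexan-1-one | C=CC[C@]1([C@@H](O)CC(C)=C)CC(=O)CCC1(C)C | intermediate
17 | (1S,6S)-1-hydroxy-3,7,7-trimethylspiro[5.5]undec-3-en-10-one | C1C(=O)CCC(C)(C)[C@]12CC=C(C)C[C@@H]2O | intermediate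
18 | (1S,3R,4R,6R)-4-bromo-3-chloro-1-hydroxy-3,7,7-trimethylspiro[5.5]undecan-10-one | C1C(=O)CCC(C)(C)[C@]12C[C@@H](Br)[C@](C)(Cl)C[C@@H]2O | intermediate
19 | (1S,3R,4R,6R)-4-bromo-3-chloro-3,7,7-trimethyl-10-oxospiro[5.5]undecan-1-yl acetate | C1C(=O)CCC(C)(C)[C@]12C[C@@H](Br)[C@](C)(Cl)C[C@@H]2OC(C)=O | intermediate
20 | (1S,3R,4R,6R)-4-bromo-3-chloro-3,7,7-trimethyl-10-oxospiro[5.5]undec-8-en-1-yl acetate | C1C(=O)C=CC(C)(C)[C@]12C[C@@H](Br)[C@](C)(Cl)C[C@@H]2OC(C)=O | intermediate
21 | (1S,3R,4R,6S)-4-bromo-3-chloro-3,7,7-trimethyl-10-[(trimethylsilyl)oxy]spiro[5.5]undeca-8,10-dien-1-yl acetate (not isolated) | C1=C(O[Si](C)(C)C)C=CC(C)(C)[C@]12C[C@@H](Br)[C@](C)(Cl)C[C@@H]2OC(C)=O | intermediate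
22 | (1S,3R,4R,6S)-4-bromo-3-chloro-11-[(dimethylamino)methyl]-3,7,7-trimethyl-10-oxospiro[5.5]undec-8-en-1-yl acetate (C11 epimers) | CN(C)CC1C(=O)C=CC(C)(C)[C@]12C[C@@H](Br)[C@](C)(Cl)C[C@@H]2OC(C)=O | intermediate
23 | {[(1S,3R,4R,6S)-1-(acetyloxy)-4-bromo-3-chloro-3,7,7-trimethyl-10-oxospiro[5.5]undec-8-en-11-yl]methyl}trimethylazanium iodide (C11 epimers, not isolated) | C[N+](C)(C)CC1C(=O)C=CC(C)(C)[C@]12C[C@@H](Br)[C@](C)(Cl)C[C@@H]2OC(C)=O.[I-] | intermediate
24 | (1S,3R,4R,6R)-4-bromo-3-chloro-3,7,7-trimethyl-11-methylidene-10-oxospiro[5.5]undec-8-en-1-yl acetate | C=C1C(=O)C=CC(C)(C)[C@]12C[C@@H](Br)[C@](C)(Cl)C[C@@H]2OC(C)=O | target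

## Step count and least certain steps

Total: 16 steps. Longest linear sequence: 16 steps, from 1 to 24; 3, 7 and 15 are commercial.

**Step 12 (directed bromochlorination, proposed new method).** Most likely to go wrong is delivery of chloride to the wrong face. The bromonium ion on the face that carries C7 is the more hindered one, because in the chair with the C1 oxygen axial C7 is axial as well and syn to the incoming bromine. Chloride not bound to the alkoxide can then open the other bromonium ion and give the (3S,4S) trans isomer. Transannular attack of the C1 oxygen on C4 to an oxygen-bridged bicycle is a second possible diversion. The fallback uses only known reaction types, sets out from 17 and returns at 18. Boc2O and DMAP in MeCN give tert-butyl (1S,6S)-3,7,7-trimethyl-10-oxospiro[5.5]undec-3-en-1-yl carbonate F1. NBS in MeCN at 0 °C then effects a halocarbonate cyclisation. The carbonate oxygen is the only nucleophile present and is tethered to the face of the C1 oxygen, so reversible bromonium formation is funnelled through the required face and gives the cyclic carbonate (1S,3R,4R,6R)-4-bromo-3,7,7-trimethyl-10-oxospiro[5.5]undecane-1,3-diyl carbonate F2, with loss of the tert-butyl group. Treatment with 4 M HCl in dioxane at 0 °C ionises the tertiary C3–O bond with participation of the anti C4 bromine. This re-forms the same bromonium ion, which chloride opens at C3 with overall retention, and decarboxylation frees the C1 hydroxyl to give 18.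

**Step 4 (key step).** Face discrimination may be incomplete if the Lewis acid is partly held at the acetal oxygens or if uncatalysed excitation competes. Slow bond formation at the crowded β-carbon may also let the excited 4,4-dimethyl enone rearrange (lumiketone type) or add head-to-tail. A residual minor enantiomer would become a diastereomer in step 10 and could be removed there. The fallback sets out from 6 and 7 and returns at 8. Irradiation at 350 nm in CH2Cl2 at −78 °C without Lewis acid gives racemic (1RS,6RS)-6-(1,3-dioxolan-2-yl)-5,5-dimethyl-8-methylidenebicyclo[4.2.0]octan-2-one F3. Addition of lithiated (S)-N,S-dimethyl-S-phenylsulfoximine in THF at −78 °C converts the enantiomers into two diastereomers that are separated by chromatography. These are the β-hydroxy sulfoximine of the (1S,6S) ketone, (1S,6S)-6-(1,3-dioxolan-2-yl)-5,5-dimethyl-8-methylidene-2-{[(S)-N-methyl-S-phenylsulfonimidoyl]methyl}bicyclo[4.2.0]octan-2-ol F4, and its (1R,6R) counterpart F5; the C2 configuration follows from attack on the less hindered face and is not assigned. Thermolysis of F4 in toluene at 110 °C expels the sulfoximine and returns enantiopure 8.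

**Step 10 (methallylation).** Addition to the doubly neopentyl aldehyde may be slow, which would let the borane add to the ring ketone or erode facial control. The fallback sets out from 14 and returns at 16. It replaces the stoichiometric chiral dialkylborane by a boronic ester that is inert to ketones: methallylboronic acid pinacol ester with a chiral phosphoric acid catalyst (TRIP, antipode chosen for Si-face attack) in toluene at −30 °C. Any C1 epimer is removed by chromatography.

**Step 15 (Mannich reaction at C11).** Reaction of 21 at the carbon next to the quaternary C6 may be slow, so that desilylation back to 20 wins, and forcing conditions could cost HBr or HCl. The fallback sets out from 20 (through 21) and returns at 24. Aqueous formaldehyde with Yb(OTf)3 (Mukaiyama-type hydroxymethylation of the silyl dienol ether) gives (1S,3R,4R,6S)-4-bromo-3-chloro-11-(hydroxymethyl)-3,7,7-trimethyl-10-oxospiro[5.5]undec-8-en-1-yl acetate F6. MsCl and Et3N in CH2Cl2 convert it into the mesylate, (1S,3R,4R,6S)-4-bromo-3-chloro-11-[(methanesulfonyloxy)methyl]-3,7,7-trimethyl-10-oxospiro[5.5]undec-8-en-1-yl acetate F7, which eliminates in the flask to 24.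

**Step 2 (dithiane addition).** The 1,2-addition is slowed by the adjacent CMe2 group, and γ-deprotonation of the vinylogous ester may take over. The fallback sets out from 2 and returns at 6. Vinylmagnesium bromide with CeCl3 in THF gives the carbinol 1-ethenyl-6,6-dimethyl-3-(2-methylpropoxy)cyclohex-2-en-1-ol F8, and dilute HCl converts it into 3-ethenyl-4,4-dimethylcyclohex-2-en-1-one F9. Lemieux–Johnson cleavage (catalytic OsO4, NaIO4, 2,6-lutidine, dioxane/water) of the terminal alkene gives 6,6-dimethyl-3-oxocyclohex-1-ene-1-carbaldehyde F10. Selective acetalisation of the aldehyde (ethane-1,2-diol, PPTS, PhH, reflux) gives 6.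

## Further compounds

F1 | step 12 | tert-butyl (1S,6S)-3,7,7-trimethyl-10-oxospiro[5.5]undec-3-en-1-yl carbonate | C1C(=O)CCC(C)(C)[C@]12CC=C(C)C[C@@H]2OC(=O)OC(C)(C)C
F2 | step 12 | (1S,3R,4R,6R)-4-bromo-3,7,7-trimethyl-10-oxospiro[5.5]undecane-1,3-diyl carbonate | C1C(=O)CCC(C)(C)[C@]12C[C@@H](Br)[C@](C)(O3)C[C@@H]2OC3=O
F3 | step 4 | (1RS,6RS)-6-(1,3-dioxolan-2-yl)-5,5-dimethyl-8-methylidenebicyclo[4.2.0]octan-2-one (racemate) | C=C1CC2(C3OCCO3)C1C(=O)CCC2(C)C
F4 | step 4 | (1S,6S)-6-(1,3-dioxolan-2-yl)-5,5-dimethyl-8-methylidene-2-{[(S)-N-methyl-S-phenylsulfonimidoyl]methyl}bicyclo[4.2.0]octan-2-ol (C2 not assigned) | C=C1C[C@]2(C3OCCO3)[C@H]1C(O)(C[S@@](=O)(=NC)c1ccccc1)CCC2(C)C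
F5 | step 4 | (1R,6R)-6-(1,3-dioxolan-2-yl)-5,5-dimethyl-8-methylidene-2-{[(S)-N-methyl-S-phenylsulfonimidoyl]methyl}bicyclo[4.2.0]octan-2-ol (C2 not assigned) | C=C1C[C@@]2(C3OCCO3)[C@@H]1C(O)(C[S@@](=O)(=NC)c1ccccc1)CCC2(C)C
F0 | step 10 | none | none
F6 | step 15 | (1S,3R,4R,6S)-4-bromo-3-chloro-11-(hydroxymethyl)-3,7,7-trimethyl-10-oxospiro[5.5]undec-8-en-1-yl acetate (C11 epimers) | OCC1C(=O)C=CC(C)(C)[C@]12C[C@@H](Br)[C@](C)(Cl)C[C@@H]2OC(C)=O
F7 | step 15 | (1S,3R,4R,6S)-4-bromo-3-chloro-11-[(methanesulfonyloxy)methyl]-3,7,7-trimethyl-10-oxospiro[5.5]undec-8-en-1-yl acetate (C11 epimers) | CS(=O)(=O)OCC1C(=O)C=CC(C)(C)[C@]12C[C@@H](Br)[C@](C)(Cl)C[C@@H]2OC(C)=O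
F8 | step 2 | 1-ethenyl-6,6-dimethyl-3-(2-methylpropoxy)cyclohex-2-en-1-ol (racemic) | C=CC1(O)C=C(OCC(C)C)CCC1(C)C
F9 | step 2 | 3-ethenyl-4,4-dimethylcyclohex-2-en-1-one | C=CC1=CC(=O)CCC1(C)C
F10 | step 2 | 6,6-dimethyl-3-oxocyclohex-1-ene-1-carbaldehyde | O=CC1=CC(=O)CCC1(C)C
A1 | alternative 1 | (6R)-3,7,7-trimethylspiro[5.5]undeca-3,8-dien-1-one | CC1(C)C=CCC[C@@]12CC=C(C)CC2=O
A2 | alternative 1 | (2R)-7-methyl-2-(2-methylprop-1-en-1-yl)-3,4,5,8-tetrahydro-2H-chromene | CC(C)=C[C@H]1CCC2=C(O1)CC(C)=CC2
A3 | alternative 2 | (1S,3R,4R,6R)-4-bromo-3-chloro-3,7,7-trimethyl-10-oxospiro[5.5]undecan-1-yl acetate | CC1(C)CCC(=O)C[C@@]12C[C@@H](Br)[C@](C)(Cl)C[C@@H]2OC(C)=O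
A4 | alternative 2 | (1S,2R,4R,5R)-4-bromo-5-chloro-5-methyl-2-(2-oxobut-3-en-1-yl)-2-(prop-1-en-2-yl)cyclohexyl acetate | C=CC(=O)C[C@]1(C(C)=C)C[C@@H](Br)[C@](C)(Cl)C[C@@H]1OC(C)=O
A5 | alternative 3 | (1S,6S,7S)-6-methoxy-4,11,11-trimethyltricyclo[5.4.0.0^1,6]undec-3-en-8-one | CO[C@]12CC(C)=CC[C@@]1(C(C)(C)CCC3=O)[C@@H]23
A6 | alternative 3 | 1-diazo-5-(2-methoxy-4-methylcyclohexa-1,4-dien-1-yl)-5-methylhexan-2-one | COC1=C(C(C)(C)CCC(=O)C=[N+]=[N-])CC=C(C)C1
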